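## Analysis of the target

The target 14 is apigenin (ring A the 5,7-dihydroxylated benzo ring, ring C the pyran-4-one, ring B the 4-hydroxyphenyl group) carrying a 2-carboxy-1-phenylethyl chain at C8 of ring A. It has one stereocenter, the methine that joins C8, the phenyl group and the CH2CO2H arm. The CIP order flavonyl C8 > phenyl > CH2CO2H > H makes it R, and with no second stereocenter the problem is one of absolute configuration only. The two aryl groups on that carbon differ mainly in their ortho substitution, so the stereocenter is a diarylmethine in which a phenyl group must be told from a doubly ortho-oxygenated aryl group. The sensitive groups are three phenols (air-sensitive as phenoxides) and the chromone, which hot alkali opens. With the 5- and 7-hydroxyls both free, hot acid can open and reclose the chromone and so move the chain from C8 to C6. The C7 hydroxyl and the carboxyl can also close to a six-membered dihydrocoumarin lactone. A second difficulty is regiochemical, since C6 and C8 of a 5,7-dioxygenated flavone are hard to tell apart by electrophilic substitution. The strategy rests on the array O7–C7–C8–CH(Ph)–CH2–C(=O), which is a latent 4-phenyl-3,4-dihydrocoumarin. Its dehydro form is a 4-phenylcoumarin whose ring holds the 3,3-diarylacrylate in one geometry, so the stereocenter can be made by adding hydrogen to one face of an alkene of defined shape.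

## Retrosynthetic reasoning

Position mapping used throughout: coumarin C4 becomes the stereocenter, C4a becomes flavone C8, C5–O becomes O1, C6 becomes C4a, C7–O becomes C5–O, C8 becomes C6, and the lactone oxygen becomes O7.

**14 to 11.** The O–CH3 bonds at O5 and O4' are cut, which leads back to the (R)-acid 11, the 5,4'-dimethyl ether of the target. Methyl is chosen because it survives Lewis acid, strong base, the oxidative cyclisation and the hydrogenation. O7 stays free because it is the lactone oxygen of the earlier intermediates. The forward reaction has to cleave two aryl methyl ethers without touching the stereocenter. It passes through the lactone 12 and the salt 13, which are not isolated.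

**11 to 9.** The two C–H bonds at the stereocenter and at the neighbouring CH2 are cut, giving the disodium (Z)-acrylate 9. This is the only stereocenter, no C–C bond has to be made, and the alkene geometry is unambiguous. The forward reaction must add hydrogen to one face and leave the chromone C2=C3 bond alone.

**9 to 8.** The O7–C(=O) bond is re-formed on paper, giving the fused 4-phenylcoumarin–flavone 8. Opening a ring in which aryl and carboxyl are held cis can only give the Z acrylate, so the geometry needed for the key step costs one saponification.

**8 to 7, then to 4 and 5.** Ring C is cut at O1–C2 and at C2–C3, leading through the 2'-hydroxychalcone 7 to the acetylcoumarin 4 and 4-methoxybenzaldehyde 5. Building the flavone on a finished coumarin turns the C6/C8 problem of ring A into the question of which ortho oxygen closes ring C. The methyl ether on the other oxygen answers that question.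

**4 to 3 to 2.** The C6–acetyl bond is cut and traced to an acyl shift from O5 (acetate 3, phenol 2). The ortho relationship to O5 picks C6 over C8, and the chelated hydroxy ketone is the stable isomer.

**2 to 1.** The O7–CH3 bond is cut, giving 5,7-dihydroxy-4-phenylcoumarin 1. It carries ring A, both oxygens, the phenyl group and the three carbons of the side chain. The peri phenyl group shields O5, so O7 is alkylated first.

## Alternatives that were turned down

Alternative 1: The cut is through C8–C8a of ring A and O1–C2 of ring C, so that both rings come from an open chain stored as the 3-acyl-4-methoxy-2-pyranone A2, which already holds the stereocenter. In the forward step an alkoxide opens the pyranone, the C8 methylene condenses onto the freed ester carbon (Claisen), ring A aromatises, and acid closes ring C from the new C8a hydroxyl onto the aroyl ketone to give ester A1.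
- For: the position of the side chain is written into the chain, so there is no C6/C8 question and no acyl shift. On this point it is stronger than the chosen route, whose ring-A pattern rests on a selective O-methylation and a Fries shift.
- Against: it does not make the stereocenter but moves it into an earlier asymmetric step and a multi-step assembly of A2. After opening, A2 has three enolisable positions and two ester electrophiles, so folding onto the side-chain ester or aldol closure can compete. The needed nucleophile, C8, is the most hindered, next to the stereocenter. A1 still pairs the 7-OH with an ester and will lactonise, so the end game is no shorter.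
- Comparison: the chosen route buys ring A and the lactone skeleton in 1 and puts the risk into one catalytic step.

Alternative 2: The cut is the bond between the stereocenter and the phenyl group, leading to the phenyl-free fused coumarin A4 and phenylboronic acid A5. In the forward step an aryl–rhodium species (monovalent rhodium with a chiral ligand), formed by transmetallation from A5, adds to the β-carbon of the unsaturated lactone, and protonation releases lactone A3.
- For: conjugate arylation of coumarins is a well-established enantioselective route to 4-aryl-dihydrocoumarins, and the product is a crystallisable lactone. On precedent for high enantioselectivity it is at least as strong as the chosen step, arguably stronger.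
- Against: the acceptor carbon is peri to the chromone oxygen O1 and must receive an aryl group, not a hydrogen. The chromone C2=C3 enone of A4 is a second acceptor for aryl–rhodium. A4 needs the same kind of sequence from a coumarin without the 4-phenyl group, where the two hydroxyls are less differentiated, so the O-methylation that fixes the ring fusion is less selective.
- Comparison: the step count is about equal. The chosen strategy has every carbon of the side chain in place from 1 and delivers only hydrogen to the hindered carbon.

Alternative 3: The cuts are the CH2–CO2 bond and the C–H bond at the stereocenter, leading to the 1,1-diarylethene A7. In the forward step a chiral palladium hydride adds across the alkene with palladium on the terminal carbon, a carbonyl ligand inserts, and the acyl is captured as the methyl ester A6.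
- For: it is convergent, since the alkene comes from a cross-coupling at C8 of a flavone. The homologation is atom-economic, and with all phenols methylated there is no lactone chemistry during the key step. It is stronger than the chosen route on convergence.
- Against: the stereocenter forms in a hydropalladation that β-hydride elimination can reverse, so configuration can be lost before carbonylation. The catalyst has no anchoring group to help it tell phenyl from flavonyl. A6 carries an unchelated 7-methyl ether and a methyl ester in addition to the two ethers of 11. The C6/C8 question returns as a halogenation problem.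
- Comparison: its key step is the farthest from known ground and its end game the longest.

Key step: step 7

Assumptions:
- The sense of induction of Chiraphos, 2,3-bis(diphenylphosphino)butane, on dianion 9 cannot be derived on paper. The configuration of the acid from the first run settles the choice of antipode.
- Compound 1 is taken as a catalogue compound.
- The open hydroxy acid 14 is taken to be isolable without reclosure when it is set free cold at pH 3 and not heated.

## Route

Step 1
Reactants: 1 5,7-dihydroxy-4-phenyl-2H-chromen-2-one
Product: 2 5-hydroxy-7-methoxy-4-phenyl-2H-chromen-2-one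
Conditions: MeI (1.05 equiv), K2CO3 (1.05 equiv), acetone, rt
Reagents that add atoms: iodomethane, CI
Why: Williamson ether synthesis; with one equivalent of base the more acidic, unhindered 7-phenoxide is alkylated, while the 5-OH lies in the peri pocket beside the twisted 4-phenyl group and should react more slowly.

Step 2
Reactants: 2 5-hydroxy-7-methoxy-4-phenyl-2H-chromen-2-one
Product: 3 7-methoxy-2-oxo-4-phenyl-2H-chromen-5-yl acetate
Conditions: Ac2O, pyridine, DMAP (cat.), rt
Reagents that add atoms: acetic anhydride, CC(=O)OC(C)=O
Why: DMAP-catalysed O-acylation of the only free hydroxyl; the hindered 5-OH is driven to the aryl acetate needed for the acyl shift.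

Step 3
Reactants: 3 7-methoxy-2-oxo-4-phenyl-2H-chromen-5-yl acetate
Product: 4 6-acetyl-5-hydroxy-7-methoxy-4-phenyl-2H-chromen-2-one
Conditions: BF3·OEt2 (4 equiv), PhCl, 110 °C; then aq. NaOAc
Reagents that add atoms: none
Why: Fries rearrangement; the only free position ortho to O5 is C6, and the ketone formed there is held by boron between O5 and the carbonyl, which should make it the thermodynamic sink over the unchelated C8 isomer. BF3 is used in place of AlCl3 because it leaves an aryl methyl ether ortho to a ketone intact.

Step 4
Reactants: 4 6-acetyl-5-hydroxy-7-methoxy-4-phenyl-2H-chromen-2-one; 5 4-methoxybenzaldehyde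
Product: 7 (E)-5-hydroxy-7-methoxy-6-[3-(4-methoxyphenyl)prop-2-enoyl]-4-phenyl-2H-chromen-2-one, via the ring-opened tripotassium chalcone salt 6 (not isolated)
Conditions: KOH (50% aq.), EtOH, rt; then 2 M HCl, 0 °C
Reagents that add atoms: none
Why: Claisen–Schmidt condensation; the methyl ketone enolate adds to the non-enolisable aldehyde and E1cB loss of water gives the E enone. In aqueous KOH the lactone is open as trianion 6, and acidification should reclose it at once because the acrylate is Z with the phenol cis to the carboxyl.

Step 5
Reactants: 7 (E)-5-hydroxy-7-methoxy-6-[3-(4-methoxyphenyl)prop-2-enoyl]-4-phenyl-2H-chromen-2-one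
Product: 8 5-methoxy-2-(4-methoxyphenyl)-10-phenyl-4H,8H-pyrano[2,3-f]chromene-4,8-dione
Conditions: I2 (10 mol %), DMSO, 120 °C
Reagents that add atoms: none
Why: iodine-catalysed oxidative cyclisation of a 2'-hydroxychalcone; oxa-Michael closure forms O1–C2, iodination alpha to the ketone and loss of HI give the chromone, and DMSO turns HI back into I2. The methyl ether on the other ortho oxygen leaves only one phenol able to close, so only the angular ring system, with the lactone on O7 and C8 of the flavone, can form.

Step 6
Reactants: 8 5-methoxy-2-(4-methoxyphenyl)-10-phenyl-4H,8H-pyrano[2,3-f]chromene-4,8-dione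
Product: 9 disodium (Z)-3-[5-methoxy-2-(4-methoxyphenyl)-7-oxido-4-oxo-4H-chromen-8-yl]-3-phenylprop-2-enoate
Conditions: NaOH (2.05 equiv), MeOH/H2O, rt, Ar, dark; evaporate
Reagents that add atoms: sodium hydroxide, [Na+].[OH-]
Why: lactone saponification; hydroxide adds to the lactone carbonyl and the C7 phenoxide leaves, and because aryl and carboxyl were cis in the ring only the Z acrylate can form. The dianion cannot reclose while basic, light is excluded to avoid Z/E isomerisation, and two equivalents of cold dilute base should not open the chromone.

Step 7
Reactants: 9 disodium (Z)-3-[5-methoxy-2-(4-methoxyphenyl)-7-oxido-4-oxo-4H-chromen-8-yl]-3-phenylprop-2-enoate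
Product: 11 (R)-3-[7-hydroxy-5-methoxy-2-(4-methoxyphenyl)-4-oxo-4H-chromen-8-yl]-3-phenylpropanoic acid, via the disodium (R)-propanoate 10 (not isolated)
Conditions: [Rh(cod)2]BF4 (2 mol %), Chiraphos (2.2 mol %; in the antipode that leads to the R acid), H2 (20 bar), degassed MeOH, 40 °C; then 1 M HCl, 0 °C, pH 3
Reagents that add atoms: none
Why: This is a carboxylate-directed asymmetric alkene hydrogenation, and its closest known relative is the rhodium- or ruthenium-diphosphine hydrogenation of sodium (Z)-3-aryl-3-(2-hydroxyaryl)acrylates made by opening 4-arylcoumarins. Hydrogen removes cyclooctadiene from the precatalyst, and the solvated monovalent rhodium diphosphine cation binds dianion 9 through the carboxylate and the C=C bond, with the neighbouring C7 phenoxide as a possible second anchor. H2 then adds to give a trivalent rhodium dihydride, one hydride migrates to the alkene, and reductive elimination forms the second C–H bond, so both hydrogens arrive on the same face. No ring is closed. The one new stereocenter, the former β-carbon, is set by the chiral diphosphine, which decides which face of the bound alkene meets the metal. The substrate helps by entering as a single Z isomer inherited from lactone 8, so E and Z isomers giving opposite enantiomers cannot arise. The step needs enantioface selectivity and chemoselectivity over the chromone C2=C3 bond, the C4 carbonyl and the aryl ethers; the chromone alkene is an electron-rich vinylogous ester with no anionic anchor beside it and should not bind the cationic metal. Cold acidification of salt 10 then gives acid 11 without closing the lactone.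

Step 8
Reactants: 11 (R)-3-[7-hydroxy-5-methoxy-2-(4-methoxyphenyl)-4-oxo-4H-chromen-8-yl]-3-phenylpropanoic acid
Product: 14 (R)-3-[5,7-dihydroxy-2-(4-hydroxyphenyl)-4-oxo-4H-chromen-8-yl]-3-phenylpropanoic acid, via the (R)-dihydrocoumarin lactone 12 (not isolated), via the trilithium salt of the target 13 (not isolated)
Conditions: BBr3 (8 equiv), CH2Cl2, −78 °C → rt; ice-water; then LiOH (3.3 equiv), THF/H2O, 0 °C → rt, Ar; then 1 M HCl, 0 °C, pH 3
Reagents that add atoms: lithium hydroxide, [Li+].[OH-]
Why: Lewis-acid ether cleavage; boron binds each ether oxygen and bromide removes the methyl group by SN2, the 5-methoxy group first because boron is chelated by the C4 carbonyl and the 4'-methoxy group on warming. The boron-bound carboxyl and 7-phenol should close to lactone 12, which LiOH reopens to salt 13, and cold acidification gives the open acid. No bond to the stereocenter is made or broken and its C–H is not acidic, so the configuration from step 7 should be kept.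

## Compound list

1 | 5,7-dihydroxy-4-phenyl-2H-chromen-2-one | O=c1cc(-c2ccccc2)c2c(O)cc(O)cc2o1 | starting material
2 | 5-hydroxy-7-methoxy-4-phenyl-2H-chromen-2-one | O=c1cc(-c2ccccc2)c2c(O)cc(OC)cc2o1 | intermediate
3 | 7-methoxy-2-oxo-4-phenyl-2H-chromen-5-yl acetate | CC(=O)Oc1cc(OC)cc2oc(=O)cc(-c3ccccc3)c12 | intermediate
4 | 6-acetyl-5-hydroxy-7-methoxy-4-phenyl-2H-chromen-2-one | CC(=O)c1c(OC)cc2oc(=O)cc(-c3ccccc3)c2c1O | intermediate
5 | 4-methoxybenzaldehyde | COc1ccc(C=O)cc1 | starting material
6 | tripotassium (Z)-3-{2,6-dioxido-4-methoxy-3-[(E)-3-(4-methoxyphenyl)prop-2-enoyl]phenyl}-3-phenylprop-2-enoate | [K+].[K+].[K+].[O-]C(=O)/C=C(/c1ccccc1)c1c([O-])cc(OC)c(C(=O)/C=C/c2ccc(OC)cc2)c1[O-] | intermediate (not isolated)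
7 | (E)-5-hydroxy-7-methoxy-6-[3-(4-methoxyphenyl)prop-2-enoyl]-4-phenyl-2H-chromen-2-one | COc1ccc(/C=C/C(=O)c2c(OC)cc3oc(=O)cc(-c4ccccc4)c3c2O)cc1 | intermediate
8 | 5-methoxy-2-(4-methoxyphenyl)-10-phenyl-4H,8H-pyrano[2,3-f]chromene-4,8-dione | O=c1cc(-c2ccccc2)c2c(o1)cc(OC)c1c(=O)cc(-c3ccc(OC)cc3)oc12 | intermediate
9 | disodium (Z)-3-[5-methoxy-2-(4-methoxyphenyl)-7-oxido-4-oxo-4H-chromen-8-yl]-3-phenylprop-2-enoate | [Na+].[Na+].[O-]C(=O)/C=C(/c1ccccc1)c1c([O-])cc(OC)c2c(=O)cc(-c3ccc(OC)cc3)oc12 | intermediate
10 | disodium (R)-3-[5-methoxy-2-(4-methoxyphenyl)-7-oxido-4-oxo-4H-chromen-8-yl]-3-phenylpropanoate | [Na+].[Na+].[O-]C(=O)C[C@H](c1ccccc1)c1c([O-])cc(OC)c2c(=O)cc(-c3ccc(OC)cc3)oc12 | intermediate (not isolated)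
11 | (R)-3-[7-hydroxy-5-methoxy-2-(4-methoxyphenyl)-4-oxo-4H-chromen-8-yl]-3-phenylpropanoic acid | O=C(O)C[C@H](c1ccccc1)c1c(O)cc(OC)c2c(=O)cc(-c3ccc(OC)cc3)oc12 | intermediate
12 | (10R)-5-hydroxy-2-(4-hydroxyphenyl)-10-phenyl-9,10-dihydro-4H,8H-pyrano[2,3-f]chromene-4,8-dione | O=C1C[C@H](c2ccccc2)c2c(O1)cc(O)c1c(=O)cc(-c3ccc(O)cc3)oc12 | intermediate (not isolated)
13 | trilithium (R)-3-[5-hydroxy-7-oxido-2-(4-oxidophenyl)-4-oxo-4H-chromen-8-yl]-3-phenylpropanoate | [Li+].[Li+].[Li+].[O-]C(=O)C[C@H](c1ccccc1)c1c([O-])cc(O)c2c(=O)cc(-c3ccc([O-])cc3)oc12 | intermediate (not isolated)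
14 | (R)-3-[5,7-dihydroxy-2-(4-hydroxyphenyl)-4-oxo-4H-chromen-8-yl]-3-phenylpropanoic acid | O=C(O)C[C@H](c1ccccc1)c1c(O)cc(O)c2c(=O)cc(-c3ccc(O)cc3)oc12 | target

## Step count and least certain steps

Total: 8 steps. Longest linear sequence: 8 steps, from 1 to 14; aldehyde 5 enters at step 4.

**Step 7 (key step).** The most likely failure is slow turnover or incomplete face selection. The aryl group on the alkene is flanked on both sides (C7 phenoxide and ring oxygen O1), twists out of the alkene plane and partly shields both faces, which goes beyond the singly ortho-substituted substrates of the closest known cases. A second possibility is partial reduction of the chromone C2=C3 bond if the pressure has to be raised. Fallback by resolution, setting out from 9: hydrogenation with the achiral, more active [Rh(cod)(dppb)]BF4 (dppb is 1,4-bis(diphenylphosphino)butane) at higher pressure and temperature, followed by cold acidification, should give racemic 3-[7-hydroxy-5-methoxy-2-(4-methoxyphenyl)-4-oxo-4H-chromen-8-yl]-3-phenylpropanoic acid F1. Preparative chromatography on a chiral stationary phase would separate it into 11 and its enantiomer, (S)-3-[7-hydroxy-5-methoxy-2-(4-methoxyphenyl)-4-oxo-4H-chromen-8-yl]-3-phenylpropanoic acid F2, and the route is rejoined at 11. If the face selection is substantial but incomplete, lactone 12 can instead be taken out after the BBr3 stage of step 8 and recrystallised.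

**Step 3.** The acetyl group may migrate to C8 (para to O5), or the shift may be sluggish in the crowded position beside the peri phenyl group. Fallback with ortho-specific C1 delivery, setting out from 2: MgCl2, Et3N and paraformaldehyde in MeCN at reflux should formylate only the carbon ortho to the phenol oxygen, because the magnesium phenoxide delivers formaldehyde internally. This gives 5-hydroxy-7-methoxy-2-oxo-4-phenyl-2H-chromene-6-carbaldehyde F3. MeMgBr (2.2 equiv, THF, −78 °C) should add to the aldehyde much faster than to the conjugated lactone, giving 5-hydroxy-6-(1-hydroxyethyl)-7-methoxy-4-phenyl-2H-chromen-2-one F4. MnO2 in CH2Cl2 oxidises the benzylic alcohol, and the route is rejoined at 4.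

**Step 8.** The unactivated 4'-methyl ether may cleave incompletely. Long exposure to acid after both the 5- and 7-oxygens are free may cause chromone opening and reclosure that moves the chain to C6. The lactone may partly reclose during the final acidification. Fallback by deprotecting before the stereocenter exists, setting out from 8: BBr3 in CH2Cl2, at reflux if needed since nothing stereochemical is at stake and O7 is locked in the lactone, should give 5-hydroxy-2-(4-hydroxyphenyl)-10-phenyl-4H,8H-pyrano[2,3-f]chromene-4,8-dione F5. NaOH (3.05 equiv) opens it to trisodium (Z)-3-[5-hydroxy-7-oxido-2-(4-oxidophenyl)-4-oxo-4H-chromen-8-yl]-3-phenylprop-2-enoate F6. Hydrogenation under the conditions of step 7 and cold acidification then rejoin the route at 14.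

**Step 1.** Site selectivity may be lost or both phenols may be methylated, since only acidity and peri shielding separate them. Fallback that fixes the site by selective deacylation, setting out from 1: Ac2O and pyridine give 2-oxo-4-phenyl-2H-chromene-5,7-diyl diacetate F7. Thiophenol with imidazole in NMP at 0 °C should remove only the unhindered 7-acetate, whose phenoxide is the better leaving group, giving 7-hydroxy-2-oxo-4-phenyl-2H-chromen-5-yl acetate F8. Mitsunobu methylation (MeOH, PPh3, DIAD, THF) of the free 7-OH rejoins the route at 3 and makes step 2 unnecessary.

## Further compounds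

F1 | step 7 | racemic 3-[7-hydroxy-5-methoxy-2-(4-methoxyphenyl)-4-oxo-4H-chromen-8-yl]-3-phenylpropanoic acid | O=C(O)CC(c1ccccc1)c1c(O)cc(OC)c2c(=O)cc(-c3ccc(OC)cc3)oc12
F2 | step 7 | (S)-3-[7-hydroxy-5-methoxy-2-(4-methoxyphenyl)-4-oxo-4H-chromen-8-yl]-3-phenylpropanoic acid | O=C(O)C[C@@H](c1ccccc1)c1c(O)cc(OC)c2c(=O)cc(-c3ccc(OC)cc3)oc12
F3 | step 3 | 5-hydroxy-7-methoxy-2-oxo-4-phenyl-2H-chromene-6-carbaldehyde | O=Cc1c(OC)cc2oc(=O)cc(-c3ccccc3)c2c1O
F4 | step 3 | 5-hydroxy-6-(1-hydroxyethyl)-7-methoxy-4-phenyl-2H-chromen-2-one (racemic) | CC(O)c1c(OC)cc2oc(=O)cc(-c3ccccc3)c2c1O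
F5 | step 8 | 5-hydroxy-2-(4-hydroxyphenyl)-10-phenyl-4H,8H-pyrano[2,3-f]chromene-4,8-dione | O=c1cc(-c2ccccc2)c2c(o1)cc(O)c1c(=O)cc(-c3ccc(O)cc3)oc12
F6 | step 8 | trisodium (Z)-3-[5-hydroxy-7-oxido-2-(4-oxidophenyl)-4-oxo-4H-chromen-8-yl]-3-phenylprop-2-enoate | [Na+].[Na+].[Na+].[O-]C(=O)/C=C(/c1ccccc1)c1c([O-])cc(O)c2c(=O)cc(-c3ccc([O-])cc3)oc12
F7 | step 1 | 2-oxo-4-phenyl-2H-chromene-5,7-diyl diacetate | CC(=O)Oc1cc(OC(C)=O)c2c(-c3ccccc3)cc(=O)oc2c1
F8 | step 1 | 7-hydroxy-2-oxo-4-phenyl-2H-chromen-5-yl acetate | CC(=O)Oc1cc(O)cc2oc(=O)cc(-c3ccccc3)c12
A1 | alternative 1 | methyl (R)-3-[7-hydroxy-5-methoxy-2-(4-methoxyphenyl)-4-oxo-4H-chromen-8-yl]-3-phenylpropanoate | COC(=O)C[C@H](c1ccccc1)c1c(O)cc(OC)c2c(=O)cc(-c3ccc(OC)cc3)oc12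
A2 | alternative 1 | methyl (R)-4-{4-methoxy-3-[3-(4-methoxyphenyl)-3-oxopropanoyl]-2-oxo-2H-pyran-6-yl}-3-phenylbutanoate | COC(=O)C[C@H](c1ccccc1)Cc1cc(OC)c(C(=O)CC(=O)c2ccc(OC)cc2)c(=O)o1
A3 | alternative 2 | (10R)-5-methoxy-2-(4-methoxyphenyl)-10-phenyl-9,10-dihydro-4H,8H-pyrano[2,3-f]chromene-4,8-dione | O=C1C[C@H](c2ccccc2)c2c(O1)cc(OC)c1c(=O)cc(-c3ccc(OC)cc3)oc12
A4 | alternative 2 | 5-methoxy-2-(4-methoxyphenyl)-4H,8H-pyrano[2,3-f]chromene-4,8-dione | O=c1ccc2c(o1)cc(OC)c1c(=O)cc(-c3ccc(OC)cc3)oc12
A5 | alternative 2 | phenylboronic acid | OB(O)c1ccccc1
A6 | alternative 3 | methyl (R)-3-[5,7-dimethoxy-2-(4-methoxyphenyl)-4-oxo-4H-chromen-8-yl]-3-phenylpropanoate | COC(=O)C[C@H](c1ccccc1)c1c(OC)cc(OC)c2c(=O)cc(-c3ccc(OC)cc3)oc12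
A7 | alternative 3 | 5,7-dimethoxy-2-(4-methoxyphenyl)-8-(1-phenylethenyl)-4H-chromen-4-one | C=C(c1ccccc1)c1c(OC)cc(OC)c2c(=O)cc(-c3ccc(OC)cc3)oc12
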